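Numbering used for every compound: C1 is the quaternary ring-fusion carbon with the methyl group, C2 and C3 are CH2, C4 is the isopropyl carbinol carbon, C5 is the ring-fusion CH, C6 carries the aroyloxy group, C7 is CH2, C8(CH3)=C9 is the alkene, and C10 carries the tigloyloxy group. β is the face of the C1 methyl group, α the opposite face.

## Analysis of the target

Target 20 is a daucane diester: a cyclopentane (ring A, C1–C5) trans-fused through the C1–C5 bond to a cycloheptene (ring B, C1 and C5–C10) with the C8=C9 double bond. It has five stereocentres: quaternary C1, the tertiary carbinol C4, C5, C6 and C10. With the C1 methyl β, H5, the C4 hydroxyl and both ester oxygens are α and the isopropyl group is β, so the methyl group, C6 and the isopropyl group all lie on the β face of ring A. On a chair-like ring B the C6 ester should be equatorial and the C10 ester axial, anti to the C1 methyl. The sensitive groups are the allylic tiglate (ionisation, deconjugation), two different esters that must not migrate or be cleaved together, a free phenol, and a tertiary alcohol 1,3 to the C6 oxygen, which invites retro-aldol cleavage and dehydration whenever C6 is a ketone. The synthesis is hard because the quaternary carbon is flanked by three stereocentres, because the trans ring fusion is the crowded arrangement and probably not the stable one at the C6 ketone stage, and because the two ring B oxygens are similar and must be told apart. The strategy rests on one feature: the oxygenated carbons C6 and C10 are bonded to the two ends of the C1–C5 bond, and C4, also oxygenated, sits next to C5. If C6 is joined to C10, a cyclobutane C1–C5–C6–C10 with vicinal oxygens appears, which is the photoadduct of a C4 enone (C5=C1) and an enediol (C6=C10).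

## Retrosynthetic reasoning

**20 to 18 (silyl groups and the C10 ester).** The O–Si bonds of 19 and the C10–O acyl bond are cut first. The tiglate goes on last because an allylic tiglate tolerates neither hydride nor enolate chemistry. The forward steps must acylate a hindered axial allylic alcohol without deconjugating the tigloyl group, and then free the phenol and the tertiary alcohol without touching either ester.

**18 to 15 (C10–H and the C8=C9 alkene).** The C10 carbinol goes back to enone 17, and 17 to the saturated ketone 15 by dehydrogenation. The cut is made here because C1 is quaternary, so the C10 ketone can only enolise toward C9 and the alkene position is automatic. Making C8 trigonal also removes the one stereocentre that the route never controls. The forward reduction has to deliver hydride from the outer face so that the alcohol ends up anti to the C1 methyl.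

**15 to 11 and 14 (C6 ester).** The aroyl group is attached before ring B is oxidised, so that it also protects the C6 oxygen and leaves C10 as the only carbonyl for the enolisation. Acid 14 comes from 12 by silylation.

**11 to 8 (C5–H, C6–H and the C4–O bond).** This is where the trans fusion is made. The hydrogen at C5 leaves the cyclobutane cis to the C1 methyl, and in aldol 7 that cis-fused arrangement is expected to be the stable one: C6 lies next to the hydroxyl, not the isopropyl group, and can hydrogen-bond to it. Base equilibration therefore cannot be relied on, and C5 has to be set under kinetic control through an enolate whose position is defined. The epoxy ketone 9 provides it: one-electron reduction breaks the C5–O bond and gives the C5=C6 enolate and nothing else. 9 comes from enone 8 by nucleophilic epoxidation. The price is that C4 and C5 are trigonal for one compound. The gain is that every diastereomer formed before 8 converges.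

**8 to 4 (C4=C5, the C6–C10 cleavage, the isopropyl group).** Enone 8 is the dehydration product of aldol 7, which is what glycol cleavage of triol 6 gives. The isopropyl group is added to photoadduct 4, where C4 is the only carbonyl, so no ketone has to be distinguished from another. The carbonyl is also consumed before the cyclobutanediol is unmasked, because a free cyclobutanol β to a ketone would invite retro-aldol cleavage of C5–C6, the wrong bond.

**4 to 2 and 3 (C1–C10 and C5–C6).** The cyclobutane is cut into enone 3 and enediol ether 2. Both are one step or less from commercial material, both rings and fourteen of the fifteen skeletal carbons arrive together, and the quaternary carbon is made in the same step. Only the face of the enone has to be controlled.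

**2 to 1.** The enediol ether is the silyl-trapped acyloin of diester 1.

## Alternatives that were turned down

**Alternative 1: oxidopyrylium (5+2) cycloaddition.** The cut is through C7–C8 and C9–C10 of ring B. In the forward sense an amine base converts acetoxypyranone A2 into its oxidopyrylium ylide, which adds across alkynyl sulfoxide A3 (enantiomer chosen for the drawn bridgehead configuration) to give the oxygen-bridged cycloheptadienone A1.
- For: one step makes the seven-membered carbocycle with the C6 carbonyl, an oxygen on C10, both methyl-bearing carbons and the C8=C9 alkene already in place. On that point it is stronger than the chosen route, which needs a dehydrogenation and carries C8 epimers for nine steps. A stoichiometric sulfinyl group is also a well-tried way to pass on absolute configuration.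
- Against: A1 contains nothing of ring A. C2–C4 would have to be annulated onto the C1=C5 enone, which means making the quaternary C1 by conjugate addition to a β-methyl enone inside a bridged bicycle and then setting C5 and C4 relative to it. The bridging oxygen sits on C7 as well as C10, so a C7–O bond next to a ketone must be cleaved reductively. The sulfinyl group has to be removed from C9 without moving the alkene.
- Comparison: the chosen photocycloaddition gives both rings and C1 in one step from two simple partners; A1 gives one ring and leaves the harder half of the molecule.

**Alternative 2: dithiane anion opening a cyclopentene oxide.** The cut is the C5–C6 bond. After deprotonation of epoxy dithiane A5, the dithiane carbon attacks C5 of the C4–C5 epoxide with inversion and gives the trans-fused hydroazulene A4 with the C4 hydroxyl free.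
- For: the ring closure is stereospecific, so the trans fusion and the C4 carbinol come from one SN2 event. This is stronger than the chosen route, which needs steps 5 to 7 and relies on a facial preference and a kinetic protonation.
- Against: A5 is itself a demanding target, with the quaternary C1 set relative to a tetrasubstituted epoxide, a carbinol next to the quaternary carbon and a Z-trisubstituted alkene, all to be made in a long linear sequence. The closure asks a hindered carbanion to attack a carbon flanked by two fully substituted carbons while forming a seven-membered ring; base-induced opening of the epoxide to an allylic alcohol is the likely competitor. After dithiane hydrolysis the C6 ketone reduction problem is the same as in the chosen route.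
- Comparison: the chosen route has the bicyclic carbon skeleton after two steps; Alternative 2 moves the stereochemical work into the preparation of A5.

**Alternative 3: catalytic asymmetric methyl addition with aldol trapping.** The cuts are C1–CH3 and C5–C6. A copper–carbene catalyst adds a methyl group from an aluminium reagent to enone A7, and the enolate is trapped by iodo aldehyde A8 to give aldol A6.
- For: the quaternary centre is made by a ground-state catalytic reaction whose scope on 3-substituted cyclopentenones is better charted than that of the photochemical step chosen here, so on certainty of absolute control it is the stronger plan. C1, C5 and C6 are set in one operation.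
- Against: no ring is closed. Ring B still has to be formed at C9–C10 after unmasking C10, with a new carbinol next to the quaternary carbon. The C6 configuration from an aluminium enolate aldol is not secured. A8 is a β,γ-unsaturated aldehyde that can slip into conjugation. The isopropyl carbinol has to be added to a cyclopentanone carrying a bulky C5 side chain.
- Comparison: more steps and more protecting-group changes for the same stereocentres; the chosen route offers both rings at once and relays every later centre from C1.

Key step: step 2

Assumption 1: the Lewis acid of step 2 is the AlBr3-activated oxazaborolidine made from (S)-α,α-bis(3,5-dimethylphenyl)prolinol and 2,4,6-trifluorophenylboronic acid. It is taken to expose to 2 the enone face that gives 4, by extension of its behaviour with six-membered enones. If the sense is opposite, the (R)-prolinol catalyst is used and nothing else changes.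

Assumption 2: C8 epimers, any cis-syn-cis photoadduct and any C4 epimer of 5 are carried on without separation, because these centres are removed at 8 and at 17.

## Route

Step 1
Reactants: 1 dimethyl 3-methylglutarate
Product: 2 4-methyl-1,2-bis(trimethylsilyloxy)cyclopent-1-ene
Conditions: Na, Me3SiCl, toluene, reflux
Reagents that add atoms: chlorotrimethylsilane, C[Si](C)(C)Cl
Why: Rühlmann variant of the acyloin condensation; the five-membered enediolate is trapped on both oxygens as it forms, which prevents Dieckmann and aldol side reactions.

Step 2
Reactants: 2 4-methyl-1,2-bis(trimethylsilyloxy)cyclopent-1-ene; 3 3-methylcyclopent-2-en-1-one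
Product: 4 cis-anti-cis tricyclic bis(trimethylsilyl) ether photoadduct (either C8 epimer)
Conditions: 2 (5 equiv), AlBr3-activated (S)-oxazaborolidine (50 mol%), hν (366 nm), CH2Cl2, −75 °C
Reagents that add atoms: none
Why: Proposed new method: the Lewis acid binds the carbonyl of 3 and shifts its absorption to longer wavelength, so that at 366 nm mainly the complex is excited, and the excited enone adds to the electron-rich alkene 2 through a triplet 1,4-diradical that closes after spin inversion; the closest known reaction types are the enantioselective intermolecular (2+2) photocycloaddition of cyclohex-2-enones with alkenes under this class of Lewis acid and the uncatalysed photocycloaddition of cyclopentenones with 1,2-bis(silyloxy)cycloalkenes. One ring is closed, the cyclobutane C1–C5–C6–C10, by stepwise formation of C1–C10 and C5–C6 (radical addition, then recombination of the 1,4-diradical), a formal (2π+2π) closure. C1 is set by the chiral ligand, which shields one enantiotopic face of the bound enone; C5 follows from C1 because a cyclobutane can only be cis-fused to the cyclopentanone; C6 and C10 are cis to each other because they come from a cyclic alkene and should lie anti to ring A for steric reasons; C8 is not controlled. Only the configuration at C1 is needed, since C5, C6, C8 and C10 all become trigonal later and the syn or anti fusion isomers converge at 8. No regiochemical question arises because the two alkene carbons of 2 are equivalent. The step needs the photochemical path to outrun Lewis acid-promoted Mukaiyama–Michael addition of 2 to 3 and desilylation of 2; the β,β-disubstitution of 3 and the low temperature work in its favour.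

Step 3
Reactants: 4 cis-anti-cis photoadduct
Product: 5 tertiary alcohol of the photoadduct (C4 hydroxyl α and isopropyl β)
Conditions: i-PrMgCl, CeCl3, THF, −78 → 0 °C
Reagents that add atoms: isopropylmagnesium chloride, CC(C)[Mg]Cl
Why: Organocerium 1,2-addition to the only carbonyl group, which suppresses enolisation at C3 and β-hydride reduction. Attack should come from the convex face, away from the cyclobutane and its inward silyloxy groups, but the C4 configuration is of no consequence because C4 becomes trigonal in step 5.

Step 4
Reactants: 5 tertiary alcohol of the photoadduct
Product: 6 cyclobutane-6,10-diol with the C4 tertiary alcohol (triol)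
Conditions: K2CO3, MeOH, 23 °C
Reagents that add atoms: none
Why: Methanolysis of the two trimethylsilyl ethers; with C4 no longer a ketone the free cyclobutanol cannot undergo retro-aldol cleavage of C5–C6.

Step 5
Reactants: 6 triol
Product: 8 enedione (C4=C5 enone with C6 and C10 ketones; either C8 epimer), via cis-fused aldol 7 (not isolated)
Conditions: Pb(OAc)4, CH2Cl2, 0 °C; then p-TsOH·H2O (cat.), toluene, 60 °C
Reagents that add atoms: none
Why: Glycol cleavage of the strained cis-1,2-cyclobutanediol through a cyclic lead diester breaks C6–C10 and releases the seven-membered ring; acid then eliminates water from the β-hydroxy ketone to the conjugated tetrasubstituted enone (aldol condensation type), the thermodynamic sink for any β,γ-isomer. C4 and C5 become trigonal, so all photoadduct diastereomers except the C8 epimers converge.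

Step 6
Reactants: 8 enedione
Product: 9 4α,5α-epoxy-6,10-diketone
Conditions: H2O2 (30% aq.), NaOH, MeOH, 0 → 23 °C
Reagents that add atoms: hydrogen peroxide, OO
Why: Weitz–Scheffer epoxidation of the s-cis enone; hydroperoxide should add to C4 anti to the C1 methyl, which is held pseudo-axial over the cyclopentene because C10 is tied back to C6 by ring B (the same sense as the α-epoxidation of steroidal 16-en-20-ones), and the enolate closes on the same face. The saturated C10 ketone is not an acceptor.

Step 7
Reactants: 9 epoxy diketone
Product: 11 trans-fused 4α,6α-dihydroxy-10-ketone, via trans-fused aldol 10 (not isolated)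
Conditions: SmI2 (5 equiv), THF/MeOH, −78 °C, then 0 °C
Reagents that add atoms: none
Why: Electron transfer to the α,β-epoxy ketone breaks the C5–O bond and gives the C5=C6 samarium enolate only; protonation from the α face (the β face is blocked by the C1 methyl and the C4 isopropyl group) should give the trans-fused aldol 10. Its chelate between O4 and the C6 carbonyl is then reduced further (samarium diiodide reduction of a β-hydroxy ketone), with hydrogen entering axially so that C1 and C7 are equatorial on the chelate ring, which gives the 6α alcohol. The unchelated C10 ketone should not react under these conditions, and pinacol coupling to C6 would need a trans-fused bicyclo[3.2.0]heptane.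

Step 8
Reactants: 12 4-hydroxybenzoic acid
Product: 14 4-(tert-butyldimethylsilyloxy)benzoic acid, via silyl ester silyl ether 13 (not isolated)
Conditions: TBSCl, imidazole, DMF, 23 °C; then AcOH, THF/H2O, 23 °C
Reagents that add atoms: tert-butyldimethylsilyl chloride, CC(C)(C)[Si](C)(C)Cl
Why: Both hydroxyl groups are silylated, and the silyl ester, far more labile than the aryl silyl ether, is hydrolysed selectively.

Step 9
Reactants: 11 keto diol; 14 4-(tert-butyldimethylsilyloxy)benzoic acid
Product: 15 6α-[4-(tert-butyldimethylsilyloxy)benzoyloxy]-4α-hydroxy-10-ketone
Conditions: EDC·HCl, DMAP, CH2Cl2, 23 °C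
Reagents that add atoms: none
Why: Steglich esterification; the equatorial secondary C6 hydroxyl is acylated and the tertiary C4 hydroxyl is not. The ester also protects C6 for the steps at C10.

Step 10
Reactants: 15 keto ester
Product: 17 8-en-10-one with C4 triethylsilyl ether and C6 aroyl ester, via triethylsilyl enol ether 16 (not isolated)
Conditions: TESOTf, Et3N, CH2Cl2, −78 → 0 °C; then Pd(OAc)2, MeCN, 40 °C
Reagents that add atoms: triethylsilyl trifluoromethanesulfonate, CC[Si](CC)(CC)OS(=O)(=O)C(F)(F)F
Why: Soft enolisation can only go toward C9 because C1 is quaternary, and the same reagent caps the tertiary alcohol. Saegusa–Ito oxidation (palladium enolate, β-hydride elimination of H8) then gives the enone and makes C8 trigonal, so the C8 epimers merge into one compound.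

Step 11
Reactants: 17 enone
Product: 18 10α-allylic alcohol
Conditions: L-Selectride (LiBH(s-Bu)3), THF, −78 °C; aq. NH4Cl
Reagents that add atoms: none
Why: 1,2-Reduction, as expected for a β,β-disubstituted enone. The bulky hydride should approach along the outer, equatorial direction, away from H5 and the C4 silyl ether on the inner face, giving the axial alcohol anti to the C1 methyl, as bulky hydrides do with ketones next to an angular methyl in trans-fused rings.

Step 12
Reactants: 18 allylic alcohol
Product: 19 10α-tiglate with C4 triethylsilyl ether and aryl silyl ether
Conditions: tigloyl chloride, pyridine, DMAP, CH2Cl2, 0 → 40 °C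
Reagents that add atoms: (E)-2-methylbut-2-enoyl chloride, C/C=C(\C)C(Cl)=O
Why: DMAP-catalysed acylation of the hindered secondary alcohol; pyridine is used instead of a trialkylamine so that no vinylketene forms and the E-configured α,β-unsaturated ester is kept.

Step 13
Reactants: 19 bis-silylated diester
Product: 20 target CNP0273650.6
Conditions: HF·pyridine, pyridine, THF, 0 → 23 °C
Reagents that add atoms: none
Why: Buffered fluoride cleaves the aryl silyl ether and the tertiary triethylsilyl ether; neither ester is attacked and the allylic tiglate is not ionised.

## Compound list

1 | dimethyl 3-methylglutarate (dimethyl 3-methylpentanedioate) | COC(=O)CC(C)CC(=O)OC | starting material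
2 | 4-methyl-1,2-bis(trimethylsilyloxy)cyclopent-1-ene | CC1CC(O[Si](C)(C)C)=C(O[Si](C)(C)C)C1 | intermediate
3 | 3-methylcyclopent-2-en-1-one | CC1=CC(=O)CC1 | starting material
4 | cis-anti-cis photoadduct: cyclobutane C1–C5–C6–C10 cis-fused to the cyclopentan-4-one C1–C5 and to the cyclopentane C6–C10; C1 methyl β, H5 β, trimethylsilyloxy groups on C6 and C10 cis to each other on the cyclobutane face that carries ring A; either C8 epimer | C[C@]12CCC(=O)[C@H]1[C@]1(O[Si](C)(C)C)CC(C)C[C@]21O[Si](C)(C)C | intermediate
5 | as 4 with C4 as tertiary carbinol: hydroxyl α (toward the cyclobutane), isopropyl β | C[C@]12CC[C@](O)(C(C)C)[C@H]1[C@]1(O[Si](C)(C)C)CC(C)C[C@]21O[Si](C)(C)C | intermediate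
6 | triol: as 5 with free hydroxyl groups on C6 and C10 | C[C@]12CC[C@](O)(C(C)C)[C@H]1[C@]1(O)CC(C)C[C@]21O | intermediate
7 | cis-fused aldol: 4α-hydroxy-4β-isopropyl-1β,8-dimethyl-5β-H-bicyclo[5.3.0]decane-6,10-dione | C[C@]12CC[C@](O)(C(C)C)[C@H]1C(=O)CC(C)CC2=O | intermediate
8 | enedione: 4-isopropyl-1β,8-dimethylbicyclo[5.3.0]dec-4-ene-6,10-dione (C4=C5) | C[C@]12CCC(C(C)C)=C1C(=O)CC(C)CC2=O | intermediate
9 | 4α,5α-epoxide of 8 (isopropyl β, C6 β on C5) | C[C@]12CC[C@@]3(C(C)C)O[C@@]13C(=O)CC(C)CC2=O | intermediate
10 | trans-fused aldol: 4α-hydroxy-4β-isopropyl-1β,8-dimethyl-5α-H-bicyclo[5.3.0]decane-6,10-dione | C[C@]12CC[C@](O)(C(C)C)[C@@H]1C(=O)CC(C)CC2=O | intermediate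
11 | keto diol: 4α,6α-dihydroxy-4β-isopropyl-1β,8-dimethyl-5α-H-bicyclo[5.3.0]decan-10-one | C[C@]12CC[C@](O)(C(C)C)[C@@H]1[C@@H](O)CC(C)CC2=O | intermediate
12 | 4-hydroxybenzoic acid | O=C(O)c1ccc(O)cc1 | starting material
13 | tert-butyldimethylsilyl 4-(tert-butyldimethylsilyloxy)benzoate | CC(C)(C)[Si](C)(C)OC(=O)c1ccc(O[Si](C)(C)C(C)(C)C)cc1 | intermediate
14 | 4-(tert-butyldimethylsilyloxy)benzoic acid | CC(C)(C)[Si](C)(C)Oc1ccc(C(=O)O)cc1 | intermediate
15 | keto ester: 11 acylated on the 6α oxygen with the 4-(tert-butyldimethylsilyloxy)benzoyl group | C[C@]12CC[C@](O)(C(C)C)[C@@H]1[C@@H](OC(=O)c3ccc(O[Si](C)(C)C(C)(C)C)cc3)CC(C)CC2=O | intermediate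
16 | 15 as C4 triethylsilyl ether and C10 triethylsilyl enol ether (C9=C10) | C[C@]12CC[C@](O[Si](CC)(CC)CC)(C(C)C)[C@@H]1[C@@H](OC(=O)c3ccc(O[Si](C)(C)C(C)(C)C)cc3)CC(C)C=C2O[Si](CC)(CC)CC | intermediate
17 | enone: 8-en-10-one with 4α-triethylsilyloxy, 4β-isopropyl, 5α-H, 6α-aroyloxy | C[C@]12CC[C@](O[Si](CC)(CC)CC)(C(C)C)[C@@H]1[C@@H](OC(=O)c3ccc(O[Si](C)(C)C(C)(C)C)cc3)CC(C)=CC2=O | intermediate
18 | 10α-allylic alcohol derived from 17 | C[C@]12CC[C@](O[Si](CC)(CC)CC)(C(C)C)[C@@H]1[C@@H](OC(=O)c3ccc(O[Si](C)(C)C(C)(C)C)cc3)CC(C)=C[C@H]2O | intermediate
19 | 10α-tiglate of 18 | C[C@]12CC[C@](O[Si](CC)(CC)CC)(C(C)C)[C@@H]1[C@@H](OC(=O)c3ccc(O[Si](C)(C)C(C)(C)C)cc3)CC(C)=C[C@H]2OC(=O)/C(C)=C/C | intermediate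
20 | CNP0273650.6: 4α-hydroxy-6α-(4-hydroxybenzoyloxy)-4β-isopropyl-1β,8-dimethyl-5α-H-10α-[(E)-2-methylbut-2-enoyloxy]bicyclo[5.3.0]dec-8-ene | C/C=C(\C)C(=O)O[C@@H]1C=C(C)C[C@H](OC(=O)c2ccc(O)cc2)[C@@H]2[C@]1(C)CC[C@]2(O)C(C)C | target

Total step count: 13. Longest linear sequence: 12 steps (steps 1 to 7 and 9 to 13, from 1 to 20); step 8 is a one-step side branch.

## Steps least certain to work

**Step 2 (key step).** Two processes can defeat it. The strong Lewis acid can promote thermal conjugate addition of the silyl enol ether 2 to the bound enone, or strip its silyl groups, before light is absorbed. And a five-membered enone may sit in the catalyst pocket differently from the six-membered enones, so facial discrimination may be poor, or unbound enone may be excited and react without control.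
Fallback (sets out from 2 and 3, returns at 8): 3 is irradiated with excess 2 at 350 nm without any Lewis acid, the known racemic photocycloaddition of cyclopentenones with 1,2-bis(silyloxy)cycloalkenes. This gives 4 together with its mirror image, ent-photoadduct F1. Steps 3 to 5 are run on the racemate, which passes through ent-tertiary alcohol F2, ent-triol F3 and ent-aldol F4 alongside 5, 6 and 7. The racemic enedione is then separated by preparative chromatography on a polysaccharide chiral stationary phase into 8 and ent-enedione F5, with the two C8 epimers of each collected together.

**Step 6.** Hydroperoxide addition to the hindered tetrasubstituted enone may be slow, and facial selectivity may be poor if the C1 methyl is not held pseudo-axial; attack from the β face would lead to the wrong C4 carbinol.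
Fallback (sets out from 8, returns at 15): the saturated C10 ketone is ketalised selectively (ethylene glycol, p-TsOH, benzene, water removal) to enone ketal F6. Corey–Bakshi–Shibata reduction with the (R)-2-methyl-oxazaborolidine and BH3·SMe2 sets the carbinol by reagent control, giving 6α-allylic alcohol F7. Hydroxyl-directed epoxidation (VO(acac)2, t-BuOOH) places the oxygen on the same face, giving α-epoxy alcohol F8. Dess–Martin oxidation gives epoxy ketone ketal F9, the conditions of step 7 give diol ketal F10, those of step 9 give ester ketal F11, and PPTS in wet acetone removes the ketal to reach 15.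

**Step 7.** The second, slower reduction is the weak part. The samarium aldolate of 10 may undergo retro-aldol cleavage or C5 epimerisation before it is reduced, the C10 ketone may be reduced as well, or hydrogen may enter C6 from the outer face and give the axial 6β alcohol.
Fallback (sets out from 9, returns at 15): the reaction is stopped after the epoxide opening (2.2 equiv SmI2, −78 °C) and 10 is isolated. Evans–Saksena reduction (Me4NBH(OAc)3, MeCN/AcOH, −30 °C) reduces only the ketone that carries the β-hydroxyl and delivers hydride from the side of O4, which should give 6β-alcohol F12. Mitsunobu esterification of F12 with 14 (PPh3, DIAD, toluene) inverts C6 by equatorial attack and gives 15 directly.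

**Step 11.** Hydride may enter from the inner face and give the equatorial 10β alcohol, conjugate reduction may compete, or enolate formation may lead to loss of the C6 aroyloxy group by vinylogous β-elimination.
Fallback (sets out from 17, returns at 19): 17 is reduced with NaBH4/CeCl3·7H2O in MeOH at −78 °C (Luche reduction), which is strictly 1,2 and should favour 10β-allylic alcohol F13. F13 is converted into 19 by Mitsunobu esterification with tiglic acid (PPh3, DIAD), which installs the ester with inversion.

## Further compounds

F1 | step 2 | ent-photoadduct (mirror image of 4) | C[C@@]12CCC(=O)[C@@H]1[C@@]1(O[Si](C)(C)C)CC(C)C[C@@]21O[Si](C)(C)C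
F2 | step 2 | ent-tertiary alcohol (mirror image of 5) | C[C@@]12CC[C@@](O)(C(C)C)[C@@H]1[C@@]1(O[Si](C)(C)C)CC(C)C[C@@]21O[Si](C)(C)C
F3 | step 2 | ent-triol (mirror image of 6) | C[C@@]12CC[C@@](O)(C(C)C)[C@@H]1[C@@]1(O)CC(C)C[C@@]21O
F4 | step 2 | ent-aldol (mirror image of 7) | C[C@@]12CC[C@@](O)(C(C)C)[C@@H]1C(=O)CC(C)CC2=O
F5 | step 2 | ent-enedione (mirror image of 8) | C[C@@]12CCC(C(C)C)=C1C(=O)CC(C)CC2=O
F6 | step 6 | enone ketal: 8 with C10 as ethylene ketal | C[C@]12CCC(C(C)C)=C1C(=O)CC(C)CC23OCCO3
F7 | step 6 | 6α-allylic alcohol of F6 | C[C@]12CCC(C(C)C)=C1[C@@H](O)CC(C)CC23OCCO3
F8 | step 6 | 4α,5α-epoxy-6α-alcohol, C10 ethylene ketal | C[C@]12CC[C@@]3(C(C)C)O[C@@]13[C@@H](O)CC(C)CC24OCCO4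
F9 | step 6 | epoxy ketone ketal: 9 with C10 as ethylene ketal | C[C@]12CC[C@@]3(C(C)C)O[C@@]13C(=O)CC(C)CC24OCCO4
F10 | step 6 | diol ketal: 11 with C10 as ethylene ketal | C[C@]12CC[C@](O)(C(C)C)[C@@H]1[C@@H](O)CC(C)CC23OCCO3
F11 | step 6 | ester ketal: 15 with C10 as ethylene ketal | C[C@]12CC[C@](O)(C(C)C)[C@@H]1[C@@H](OC(=O)c3ccc(O[Si](C)(C)C(C)(C)C)cc3)CC(C)CC24OCCO4
F12 | step 7 | 6β-alcohol (C6 epimer of 11) | C[C@]12CC[C@](O)(C(C)C)[C@@H]1[C@H](O)CC(C)CC2=O
F13 | step 11 | 10β-allylic alcohol (C10 epimer of 18) | C[C@]12CC[C@](O[Si](CC)(CC)CC)(C(C)C)[C@@H]1[C@@H](OC(=O)c3ccc(O[Si](C)(C)C(C)(C)C)cc3)CC(C)=C[C@@H]2O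
A1 | alternative 1 | 4,7-dimethyl-6-(p-tolylsulfinyl)-8-oxabicyclo[3.2.1]octa-3,6-dien-2-one | O1[C@H]2C(C)=CC(=O)[C@@H]1C(C)=C2S(=O)c1ccc(C)cc1
A2 | alternative 1 | 6-acetoxy-5-methyl-2H-pyran-3(6H)-one | CC(=O)OC1OCC(=O)C=C1C
A3 | alternative 1 | 1-methyl-4-(prop-1-ynylsulfinyl)benzene, single enantiomer at sulfur (the structures of A1 and A3 do not show the hand of the sulfinyl group) | CC#CS(=O)c1ccc(C)cc1
A4 | alternative 2 | trans-fused hydroazulene with C6 1,3-dithiane, free C4 hydroxyl and C10 tert-butyldimethylsilyl ether | CC(C)(C)[Si](C)(C)O[C@@H]1C=C(C)CC2(SCCCS2)[C@@H]2[C@]1(C)CC[C@]2(O)C(C)C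
A5 | alternative 2 | 4α,5α-epoxy-4β-isopropyl-1β-methylcyclopentane carrying on C1 the (Z)-1-(tert-butyldimethylsilyloxy)-3-methyl-4-(1,3-dithian-2-yl)but-2-enyl chain | CC(C)(C)[Si](C)(C)O[C@H](/C=C(C)\CC1SCCCS1)[C@@]1(C)CC[C@@]2(C(C)C)O[C@@H]12
A6 | alternative 3 | trans-2,3-disubstituted cyclopentanone aldol with C1, C5 and C6 set | I/C=C(C)\C[C@H](O)[C@@H]1[C@@](C)(COCOC)CCC1=O
A7 | alternative 3 | 3-(methoxymethoxymethyl)cyclopent-2-en-1-one | COCOCC1=CC(=O)CC1
A8 | alternative 3 | (Z)-4-iodo-3-methylbut-3-enal | I/C=C(C)\CC=O
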